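**Retrosynthetic overview**

1. Target: (2S,6R)-2-(4-hydroxy-3-methoxyphenyl)-6-[(1S)-1-hydroxy-2-(4-hydroxyphenyl)ethyl]oxan-4-one, 2,6-cis. Locants used throughout: O1, C2 (guaiacyl-bearing), C3, C4 (C=O), C5, C6; side chain C1′ (carbinol) and C2′ (benzylic CH2).
2. Enabling feature: the oxane ring has its ketone at C4 between two CH2 groups (C3, C5), with O1 β to it on both sides. It is therefore the hydrolysed [4+2] adduct of an aldehyde C=O (O1=C2) and a 2-silyloxy-1,3-diene (C3=C4(OSi)–C5=C6).
3. Key disconnection: O1–C6 (with C2–C3). The oxane, the only ring formed in the route, is closed by a catalytic asymmetric hetero-Diels–Alder reaction in which the aldehyde oxygen bonds to C6, setting C2 and C6 at once. Both benzene rings are bought.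
4. Diene: by soft enolisation of an (E)-enone made by Wittig olefination of an α-silyloxy aldehyde from O-benzyl-L-tyrosine, which supplies C1′. Aldehyde: vanillin as its benzyl carbonate (activating, hydrogenolysable).
5. End game: global desilylation (enol ether to C4 ketone, free C1′–OH), then hydrogenolysis of both benzyl-type groups.

Key step: step 8

Remark: the (1S,2R) antipode of the chromium catalyst is specified on the assumption that this catalyst family keeps its usual sense of induction (the (1R,2S) antipode directing dienes to the Re face of an aldehyde); the sense is assigned from recall and should be confirmed on a model aldehyde. Both antipodes are commercially available.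

**Route**

Step 1
Reactants: 1 O-benzyl-L-tyrosine
Product: 2 (2S)-3-[4-(benzyloxy)phenyl]-2-hydroxypropanoic acid
Conditions: NaNO2, 1 M H2SO4, 1,4-dioxane/H2O, 0 °C to rt
Reagents that add atoms: water, SMILES O
Why: Diazotisation–hydrolysis of the α-amino acid (deaminative hydroxylation) should proceed with net retention by double inversion through participation of the neighbouring carboxylate, so the (S) centre of L-tyrosine becomes the future C1′ carbinol in the required configuration.

Step 2
Reactants: 2 (2S)-3-[4-(benzyloxy)phenyl]-2-hydroxypropanoic acid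
Product: 3 methyl (2S)-3-[4-(benzyloxy)phenyl]-2-hydroxypropanoate
Conditions: MeOH, H2SO4 (cat.), reflux
Reagents that add atoms: methanol, SMILES CO
Why: Fischer esterification under acid catalysis should give the methyl ester without touching the stereocentre or the benzyl ether.

Step 3
Reactants: 3 methyl (2S)-3-[4-(benzyloxy)phenyl]-2-hydroxypropanoate
Product: 4 methyl (2S)-3-[4-(benzyloxy)phenyl]-2-[(tert-butyldimethylsilyl)oxy]propanoate
Conditions: TBSCl, imidazole, DMF, rt
Reagents that add atoms: tert-butyldimethylsilyl chloride, SMILES CC(C)(C)[Si](C)(C)Cl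
Why: Imidazole-promoted silylation of the secondary alcohol installs a TBS ether that should survive hydride reduction, olefination, soft enolisation and Lewis acid catalysis.

Step 4
Reactants: 4 methyl (2S)-3-[4-(benzyloxy)phenyl]-2-[(tert-butyldimethylsilyl)oxy]propanoate
Product: 5 (2S)-3-[4-(benzyloxy)phenyl]-2-[(tert-butyldimethylsilyl)oxy]propanal
Conditions: iBu2AlH (1.1 equiv), CH2Cl2, −78 °C; MeOH, then aq. potassium sodium tartrate (KNaC4H4O6)
Reagents that add atoms: none
Why: Partial reduction of an α-silyloxy ester with iBu2AlH at −78 °C should stop at the aldehyde because the tetrahedral aluminium hemiacetal persists until the quench, and the cold non-basic work-up keeps the α-stereocentre intact.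

Step 5
Reactants: 5 (2S)-3-[4-(benzyloxy)phenyl]-2-[(tert-butyldimethylsilyl)oxy]propanal; 6 1-(triphenylphosphoranylidene)propan-2-one
Product: 7 (3E,5S)-6-[4-(benzyloxy)phenyl]-5-[(tert-butyldimethylsilyl)oxy]hex-3-en-2-one
Conditions: CH2Cl2, rt
Reagents that add atoms: none
Why: Wittig olefination with the stabilised acetonyl ylide should give the (E)-enone selectively under neutral conditions that do not epimerise the α-silyloxy aldehyde.

Step 6
Reactants: 7 (3E,5S)-6-[4-(benzyloxy)phenyl]-5-[(tert-butyldimethylsilyl)oxy]hex-3-en-2-one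
Product: 8 (2S,3E)-1-[4-(benzyloxy)phenyl]-2-[(tert-butyldimethylsilyl)oxy]-5-[(triethylsilyl)oxy]hexa-3,5-diene
Conditions: Et3SiOTf, Et3N, Et2O, −78 to 0 °C; used crude after filtration through basic alumina
Reagents that add atoms: triethylsilyl trifluoromethanesulfonate, SMILES CC[Si](CC)(CC)OS(=O)(=O)C(F)(F)F
Why: Soft enolisation of the methyl ketone (kinetic deprotonation at the methyl group and O-silylation) should give the cross-conjugated 2-silyloxy-1,3-diene with the (E)-alkene and the C1′ centre unchanged.

Step 7
Reactants: 9 vanillin (4-hydroxy-3-methoxybenzaldehyde)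
Product: 10 benzyl (4-formyl-2-methoxyphenyl) carbonate
Conditions: benzyl chloroformate, Et3N, CH2Cl2, 0 °C to rt
Reagents that add atoms: benzyl chloroformate, SMILES O=C(Cl)OCc1ccccc1
Why: O-Acylation of the phenol gives an aryl benzyl carbonate that withdraws electron density from the ring, which makes the aldehyde a better heterodienophile and the later benzylic ether less prone to ionisation, and that is removable by hydrogenolysis.

Step 8
Reactants: 8 (2S,3E)-1-[4-(benzyloxy)phenyl]-2-[(tert-butyldimethylsilyl)oxy]-5-[(triethylsilyl)oxy]hexa-3,5-diene (1.3 equiv); 10 benzyl (4-formyl-2-methoxyphenyl) carbonate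
Product: 11 benzyl {4-[(2S,6R)-6-{(1S)-2-[4-(benzyloxy)phenyl]-1-[(tert-butyldimethylsilyl)oxy]ethyl}-4-[(triethylsilyl)oxy]-3,6-dihydro-2H-pyran-2-yl]-2-methoxyphenyl} carbonate
Conditions: [CrCl(C27H29NO2)] (5–10 mol %; trivalent chromium; ligand = dianion of the Schiff base from (1S,2R)-1-aminoindan-2-ol and 3-(1-adamantyl)-2-hydroxy-5-methylbenzaldehyde), powdered 4 Å molecular sieves, tert-butyl methyl ether (about 2 M), rt; filtration through Et3N-deactivated silica
Reagents that add atoms: none
Why: The chromium centre binds the aldehyde oxygen of 10 anti to the aryl group, and the electron-rich diene 8 adds in a concerted, asynchronous [4+2] cycloaddition in which C2–C3 bonding leads and the O1–C6 bond completes the ring. The closest known reaction type is the hetero-Diels–Alder reaction of unactivated aldehydes, aromatic ones included, with 4-substituted 2-silyloxy-1,3-dienes under this class of tridentate Schiff-base chromium chloride catalysts, which gives cis-2,6-disubstituted oxan-4-one enol ethers. The oxane ring is closed in the six-membered pericyclic mode (endo) from two acyclic partners, so the ring, the O1–C6 and C2–C3 bonds and two stereocentres arise in one operation. C2 is controlled by the catalyst, whose (1S,2R) antipode should expose the Si face of the aldehyde, and C6 by the endo transition state, which places the aryl group and the outside substituent of the diene terminus cis, giving (2S,6R). The (S)-silyloxy centre at C1′ should reinforce the same diene face (C–O bond near the diene plane, CH2Ar on the far side, heterodienophile anti to it), so the pairing is expected to be matched. Regioselectivity follows from the diene polarity (nucleophilic C3 terminus to the carbonyl carbon, oxygen to C6), and the rate from the carbonate, which makes the otherwise electron-rich vanillin carbonyl a competent heterodienophile.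

Step 9
Reactants: 11 benzyl {4-[(2S,6R)-6-{(1S)-2-[4-(benzyloxy)phenyl]-1-[(tert-butyldimethylsilyl)oxy]ethyl}-4-[(triethylsilyl)oxy]-3,6-dihydro-2H-pyran-2-yl]-2-methoxyphenyl} carbonate
Product: 13 benzyl {4-[(2S,6R)-6-{(1S)-2-[4-(benzyloxy)phenyl]-1-hydroxyethyl}-4-oxooxan-2-yl]-2-methoxyphenyl} carbonate, via TBS-protected oxanone 12 (not isolated)
Conditions: HF·pyridine, pyridine, THF, 0 °C to rt
Reagents that add atoms: none
Why: Fluoride-assisted protodesilylation should first convert the silyl enol ether into the C4 ketone (protonation at C5) and then cleave the secondary TBS ether, under mildly acidic conditions that avoid retro-oxa-Michael opening, epimerisation at C2 or C6 and loss of the aryl carbonate.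

Step 10
Reactants: 13 benzyl {4-[(2S,6R)-6-{(1S)-2-[4-(benzyloxy)phenyl]-1-hydroxyethyl}-4-oxooxan-2-yl]-2-methoxyphenyl} carbonate
Product: 14 (2S,6R)-2-(4-hydroxy-3-methoxyphenyl)-6-[(1S)-1-hydroxy-2-(4-hydroxyphenyl)ethyl]oxan-4-one
Conditions: H2 (1 atm), 10% Pd/C, EtOAc, rt, stopped at full conversion
Reagents that add atoms: none
Why: Catalytic hydrogenolysis should cleave the aryl benzyl ether and the benzyl carbonate (the latter with loss of carbon dioxide) much faster than the hindered secondary benzylic C2–O1 bond of the ring or the ketone, so both phenols are released under neutral conditions that leave all three stereocentres untouched.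

**Compound list**

1 | O-benzyl-L-tyrosine | N[C@@H](Cc1ccc(OCc2ccccc2)cc1)C(=O)O | starting material
2 | (2S)-3-[4-(benzyloxy)phenyl]-2-hydroxypropanoic acid | O[C@@H](Cc1ccc(OCc2ccccc2)cc1)C(=O)O | intermediate
3 | methyl (2S)-3-[4-(benzyloxy)phenyl]-2-hydroxypropanoate | O[C@@H](Cc1ccc(OCc2ccccc2)cc1)C(=O)OC | intermediate
4 | methyl (2S)-3-[4-(benzyloxy)phenyl]-2-[(tert-butyldimethylsilyl)oxy]propanoate | CC(C)(C)[Si](C)(C)O[C@@H](Cc1ccc(OCc2ccccc2)cc1)C(=O)OC | intermediate
5 | (2S)-3-[4-(benzyloxy)phenyl]-2-[(tert-butyldimethylsilyl)oxy]propanal | CC(C)(C)[Si](C)(C)O[C@@H](Cc1ccc(OCc2ccccc2)cc1)C=O | intermediate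
6 | 1-(triphenylphosphoranylidene)propan-2-one | CC(=O)C=P(c1ccccc1)(c1ccccc1)c1ccccc1 | starting material
7 | (3E,5S)-6-[4-(benzyloxy)phenyl]-5-[(tert-butyldimethylsilyl)oxy]hex-3-en-2-one | CC(=O)/C=C/[C@@H](O[Si](C)(C)C(C)(C)C)Cc1ccc(OCc2ccccc2)cc1 | intermediate
8 | (2S,3E)-1-[4-(benzyloxy)phenyl]-2-[(tert-butyldimethylsilyl)oxy]-5-[(triethylsilyl)oxy]hexa-3,5-diene | C=C(O[Si](CC)(CC)CC)/C=C/[C@@H](O[Si](C)(C)C(C)(C)C)Cc1ccc(OCc2ccccc2)cc1 | intermediate
9 | vanillin (4-hydroxy-3-methoxybenzaldehyde) | COc1cc(C=O)ccc1O | starting material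
10 | benzyl (4-formyl-2-methoxyphenyl) carbonate | COc1cc(C=O)ccc1OC(=O)OCc1ccccc1 | intermediate
11 | benzyl {4-[(2S,6R)-6-{(1S)-2-[4-(benzyloxy)phenyl]-1-[(tert-butyldimethylsilyl)oxy]ethyl}-4-[(triethylsilyl)oxy]-3,6-dihydro-2H-pyran-2-yl]-2-methoxyphenyl} carbonate | COc1cc([C@@H]2CC(O[Si](CC)(CC)CC)=C[C@H]([C@@H](O[Si](C)(C)C(C)(C)C)Cc3ccc(OCc4ccccc4)cc3)O2)ccc1OC(=O)OCc1ccccc1 | intermediate
12 | benzyl {4-[(2S,6R)-6-{(1S)-2-[4-(benzyloxy)phenyl]-1-[(tert-butyldimethylsilyl)oxy]ethyl}-4-oxooxan-2-yl]-2-methoxyphenyl} carbonate | COc1cc([C@@H]2CC(=O)C[C@H]([C@@H](O[Si](C)(C)C(C)(C)C)Cc3ccc(OCc4ccccc4)cc3)O2)ccc1OC(=O)OCc1ccccc1 | intermediate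
13 | benzyl {4-[(2S,6R)-6-{(1S)-2-[4-(benzyloxy)phenyl]-1-hydroxyethyl}-4-oxooxan-2-yl]-2-methoxyphenyl} carbonate | COc1cc([C@@H]2CC(=O)C[C@H]([C@@H](O)Cc3ccc(OCc4ccccc4)cc3)O2)ccc1OC(=O)OCc1ccccc1 | intermediate
14 | (2S,6R)-2-(4-hydroxy-3-methoxyphenyl)-6-[(1S)-1-hydroxy-2-(4-hydroxyphenyl)ethyl]oxan-4-one | COc1cc([C@@H]2CC(=O)C[C@H]([C@@H](O)Cc3ccc(O)cc3)O2)ccc1O | target

**Step count and risks**

Total step count: 10. Longest linear sequence: 9 steps (steps 1–6 and 8–10; step 7 is a one-step branch).

Steps most likely to fail:

Step 8. The cycloaddition may be slow because an aryl aldehyde is a weak heterodienophile, or the facial bias of the chiral diene may oppose the catalyst and erode diastereoselectivity. The fallback builds the same ring stepwise and sets out from enone 7 and aldehyde 10. The enol borinate of 7 is formed with Ipc2BCl and Et3N in Et2O at 0 °C, using the antipode that directs it to the Si face of the aldehyde (expected to be (+)-Ipc2BCl). It is added to 10 at −78 °C in a reagent-controlled boron aldol reaction with non-oxidative work-up, which should give benzyl {4-[(1S,4E,6S)-7-[4-(benzyloxy)phenyl]-6-[(tert-butyldimethylsilyl)oxy]-1-hydroxy-3-oxohept-4-en-1-yl]-2-methoxyphenyl} carbonate F1. Acid-catalysed 6-endo-trig oxa-Michael addition (Amberlyst-15, CH2Cl2, rt) should then close the O1–C6 bond under thermodynamic control to the 2,6-cis (diequatorial) ketone. The fallback comes back to the route at compound 12, which is desilylated under the conditions of step 9 to 13.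

Step 10. Hydrogenolysis may run on past the two O-benzyl groups and open the benzylic C2–O1 bond of the ring, which becomes more electron-rich once the para phenol is free, or reduce the ketone. The fallback is a non-reductive debenzylation that sets out from 13. BCl3 with pentamethylbenzene as cation scavenger in CH2Cl2 at −78 °C should cleave both O–CH2Ph bonds by Lewis-acid-assisted benzyl transfer to the arene, the aryl carbonic acid then losing carbon dioxide on work-up. It arrives directly at target 14 and makes no new compound (F0).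

Step 4. The partial reduction may over-reduce the ester to the primary alcohol, or the α-silyloxy aldehyde may epimerise during work-up. The fallback sets out from ester 4. Full reduction with iBu2AlH (2.5 equiv, CH2Cl2, −78 to 0 °C) should give (2S)-3-[4-(benzyloxy)phenyl]-2-[(tert-butyldimethylsilyl)oxy]propan-1-ol F2. Buffered Dess–Martin oxidation (Dess–Martin periodinane, NaHCO3, CH2Cl2, 0 °C) then comes back to the route at aldehyde 5, used at once in step 5.

Further compounds
F1 | step 8 | benzyl {4-[(1S,4E,6S)-7-[4-(benzyloxy)phenyl]-6-[(tert-butyldimethylsilyl)oxy]-1-hydroxy-3-oxohept-4-en-1-yl]-2-methoxyphenyl} carbonate | COc1cc([C@@H](O)CC(=O)/C=C/[C@@H](O[Si](C)(C)C(C)(C)C)Cc2ccc(OCc3ccccc3)cc2)ccc1OC(=O)OCc1ccccc1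
F0 | step 10 | none | none
F2 | step 4 | (2S)-3-[4-(benzyloxy)phenyl]-2-[(tert-butyldimethylsilyl)oxy]propan-1-ol | CC(C)(C)[Si](C)(C)O[C@@H](Cc1ccc(OCc2ccccc2)cc1)CO
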